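The vessel is a stirred flask of constant volume in which substrate turns into intermediate and intermediate takes up partner to give product. The recipes differ in when each charge goes in and when the warmth arrives.

| flask | substrate | partner | temperature | remark | time |
|---|---|---|---|---|---|
| ash | 20 mM | 36 mM | 0 °C | run made earlier |  |
| alder | 20 mM | 18 mM | 11 °C | run made earlier |  |
| maple | 20 mM | 27 mM | 0 °C | run made earlier |  |
| delta | 20 mM (fed, over 50 min) | 36.0 mM |  | the addition at −35 °C, then warmed to 5 °C; the feed brings no volume worth counting | 80 min |
| epsilon | 20 mM | 36.0 mM (fed, over 50 min) | 5 °C | all else is in the flask from the start; the feed brings no volume worth counting | 80 min |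
| gamma | 20 mM | 36.0 mM | 5 °C | everything together at the start | 80 min |
| zeta | 20 mM | 36.0 mM |  | everything together at the start at −35 °C, warmed to 5 °C at 50 min | 80 min |
| beta | 20 mM (in portions, 4, over 50 min) | 36.0 mM | 5 °C | first portion at the start, last at 50 min | 80 min |

| run | time / min | product / % | substrate / % |
|---|---|---|---|
| ash | 6.00 | 0 | 89 |
| ash | 15.0 | 1 | 82 |
| ash | 30.0 | 5 | 66 |
| ash | 80.0 | 17 | 36 |
| alder | 5.00 | 0 | 70 |
| alder | 12.0 | 3 | 49 |
| alder | 30.0 | 16 | 13 |
| alder | 60.0 | 21 | 4 |
| maple | 15.0 | 0 | 84 |
| maple | 30.0 | 2 | 69 |
| maple | 50.0 | 10 | 51 |
| maple | 60.0 | 9 | 45 |

(each reading ± 2 percentage points)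

- steps thought possible: substrate -> intermediate; partner + intermediate <-> product

1. the best flask by amount of product, in percent of the substrate charged; "all alike" if 1.5 percentage points covers them all (delta / epsilon / gamma / zeta / beta / all alike)
2. amount of product at the end, in percent of the substrate charged, delta
3. amount of product at the end, in percent of the substrate charged, epsilon
4. amount of product at the end, in percent of the substrate charged, gamma
5. amount of product at the end, in percent of the substrate charged, zeta
6. amount of product at the end, in percent of the substrate charged, beta

Take the first step by itself. At 30.0 min substrate stands at 66% in ash and 69% in maple, close for a scatter of 2 percentage points though [partner] differs, so its loss reads as first order and free of partner. Ash's last reading gives 0.0128 min⁻¹ at 0 °C, and alder at 30.0 min gives 0.0680 min⁻¹ at 11 °C. A straight line in the logarithm then gives 0.0273 min⁻¹ at 5 °C.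

Gamma's 80 min at that temperature make 2.19 turnovers. This turnover count, the first-order constant of substrate loss times the minutes spent at that temperature, leaves 11.2% of the substrate in gamma, and with this step alone the remaining 88.8% would be converted. Epsilon has the same count, since its substrate is in from the start. The cold adds 0.00312 turnovers in 50 min at −35 °C, which is hardly any. Zeta and delta therefore have 0.819, and beta on average 1.50, less than gamma but more than zeta.

Now add the second step. Ash holds 17% product after 1.02 turnovers, and product trailing an intermediate grows as the square of the count while little has passed on. With ash's ratio of the two steps held, this text's own reckoning puts zeta and delta near 10.9%. The same square gives gamma 77.8%, which is no estimate, because gamma's count stands well past ash's. The return step and epsilon's late partner are not reckoned here, so this reckoning commits to an order: gamma, epsilon, beta, then zeta level with delta.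

The forecast names gamma, with 33% there, 29.5% for epsilon, 22% for beta, and 10% for zeta and 10% for delta, given “only 30 warm minutes, with nothing happening in the cold”.

The flasks give 30.9% in gamma, 28.1% in epsilon, 20.5% in beta, 8.99% in zeta and 8.98% in delta. So gamma is best, by 2.8 points over epsilon against a margin of 1.5 points.

    substrate → intermediate (k = 0.0259 min⁻¹, Ea = 90.0 kJ mol⁻¹)
    partner + intermediate ⇌ product (K = 49.0 M⁻¹, k = 0.339 M⁻¹ min⁻¹, Ea = 56.0 kJ mol⁻¹, ΔH = −13.0 kJ mol⁻¹)
    (constants at 5 °C)

Substrate ends at 12.6% in gamma against the count's 11.2%, and at 45.9% in zeta against 44.1%. In gamma the substrate half-life of 27 min is about half the 57 min of intermediate by the forward second step alone, pseudo-first-order with the other concentrations as charged. At 80.0 min gamma holds more intermediate than product, 56.5% against 30.9%. A neighbour of gamma charged with 80 mM of substrate runs the same count, and its substrate ends at 12.6%.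

All runs were computed on assumed constants; scatter was added.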